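**Retrosynthetic overview**

1. Andrographolide 24 ⇐ bis-silyl ether 23 ⇐ one cation–olefin bicyclisation of the acyclic epoxy diene allylsilane 22, which already carries the finished (E)-alkylidene silyloxy lactone; the bonds cut are C4–C5 (ring A) and C9–C10 (ring B).
2. Enabling feature: in ring B, C9 lies between the exocyclic C8=C17 methylene and the methyl-bearing quaternary C10, and across ring A the equatorial C3 oxygen is antiperiplanar to C4–C5. The array C17=C8–C9 / C10=C5 / C4–C3–O (C19 as the CH2O arm) is therefore the imprint of an allylsilane terminator, a trisubstituted olefin and a (Z)-derived 2,3-epoxy alcohol initiator.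
3. 22 ⇐ vinyl iodide diol 20 (Pd carbonylative lactonisation) ⇐ skipped enyne 18 ⇐ allylic chloride 14 + (S)-but-3-yne-1,2-diol 17 (from (R)-glyceraldehyde acetonide; carries C14).
4. 14 ⇐ epoxy chloride 8 + methyl acetoacetate (dianion alkylation, Z-enol phosphate, Me3SiCH2 coupling); 8 ⇐ geranyl chloride by Still–Gennari olefination and Sharpless epoxidation (sets C3 and C4, which then control C5, C9 and C10).
5. Ring order: lactone ring (step 17), then ring A and, as the last ring of the skeleton, ring B, both in step 19.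

Key step: step 19

Remark (assumptions): atoms are numbered as in the labdane skeleton (C1–C20, lactone carbons C13–C16). Compounds 1, 4, 9 and 15 are taken as commercial. (S)-But-3-yne-1,2-diol is made in two steps rather than assumed to be purchasable.

**Route**

Step 1
Reactants: 1 geranyl chloride [(2E)-1-chloro-3,7-dimethylocta-2,6-diene]
Product: 2 racemic 3-[(3E)-5-chloro-3-methylpent-3-en-1-yl]-2,2-dimethyloxirane
Conditions: mCPBA (1.0 equiv), NaHCO3, CH2Cl2, −10 to 0 °C
Reagents that add atoms: 3-chloroperoxybenzoic acid (mCPBA), OOC(=O)c1cccc(Cl)c1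
Why: Prilezhaev epoxidation should take the remote, more electron-rich trisubstituted olefin because the 2,3-olefin is deactivated by the allylic chloride; the new stereocentre is racemic and is destroyed in step 2.

Step 2
Reactants: 2 racemic epoxygeranyl chloride
Product: 3 (4E)-6-chloro-4-methylhex-4-enal
Conditions: H5IO6 (1.1 equiv), THF/Et2O, 0 °C
Reagents that add atoms: none
Why: Periodic acid opens the epoxide at its tertiary carbon and cleaves the resulting glycol (Malaprade-type cleavage), so the aldehyde keeps the former epoxide oxygen, acetone is lost and the allylic chloride is untouched.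

Step 3
Reactants: 3 (4E)-6-chloro-4-methylhex-4-enal; 4 ethyl 2-[bis(2,2,2-trifluoroethoxy)phosphoryl]propanoate
Product: 5 ethyl (2Z,6E)-8-chloro-2,6-dimethylocta-2,6-dienoate
Conditions: KN(SiMe3)2, 18-crown-6, THF, −78 °C
Reagents that add atoms: none
Why: The Still–Gennari variant of the Horner–Wadsworth–Emmons reaction should give the kinetic Z-enoate, which puts the future C19 carbon cis to the chain; at −78 °C the aldehyde should outpace alkylation of the phosphonate anion by the allylic chloride.

Step 4
Reactants: 5 ethyl (2Z,6E)-8-chloro-2,6-dimethylocta-2,6-dienoate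
Product: 6 (2Z,6E)-8-chloro-2,6-dimethylocta-2,6-dien-1-ol
Conditions: i-Bu2AlH (2.2 equiv), CH2Cl2, −78 °C; aq. potassium sodium tartrate
Reagents that add atoms: none
Why: 1,2-Reduction of the enoate by the electrophilic aluminium hydride leaves the olefin geometry and the allylic chloride intact at −78 °C.

Step 5
Reactants: 6 (2Z,6E)-8-chloro-2,6-dimethylocta-2,6-dien-1-ol
Product: 7 [(2S,3R)-3-[(3E)-5-chloro-3-methylpent-3-en-1-yl]-2-methyloxiran-2-yl]methanol
Conditions: Ti(OiPr)4 (10 mol %), L-(+)-diethyl tartrate (12 mol %), t-BuOOH, 4 Å molecular sieves, CH2Cl2, −20 °C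
Reagents that add atoms: tert-butyl hydroperoxide, CC(C)(C)OO
Why: Sharpless asymmetric epoxidation reaches only the olefin of the allylic alcohol, and the L-(+)-tartrate ligand should select the face that gives the (2S,3R)-epoxy alcohol, so C3 (R) and the precursor configuration of C4 are set by the reagent.

Step 6
Reactants: 7 (2S,3R)-epoxy alcohol
Product: 8 tert-butyl{[(2S,3R)-3-[(3E)-5-chloro-3-methylpent-3-en-1-yl]-2-methyloxiran-2-yl]methoxy}dimethylsilane
Conditions: TBSCl, imidazole, CH2Cl2, 0 °C to rt
Reagents that add atoms: tert-butyldimethylsilyl chloride, CC(C)(C)[Si](C)(C)Cl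
Why: Standard silylation of the primary alcohol gives a bulky, weakly coordinating ether that will not direct the Lewis acid in step 19 and is removed at the end.

Step 7
Reactants: 8 silyl epoxy chloride; 9 methyl acetoacetate (methyl 3-oxobutanoate)
Product: 10 methyl (6E)-9-[(2R,3S)-3-({[tert-butyl(dimethyl)silyl]oxy}methyl)-3-methyloxiran-2-yl]-7-methyl-3-oxonon-6-enoate
Conditions: 9 (1.5 equiv), NaH then n-BuLi, THF, 0 °C; then 8, 0 °C to rt; aq. NH4Cl
Reagents that add atoms: none
Why: γ-Alkylation of the acetoacetate dianion displaces the primary allylic chloride without allylic transposition, so the E-olefin is kept, and the trisubstituted epoxide should not be opened by this stabilised carbanion.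

Step 8
Reactants: 10 β-keto ester
Product: 11 methyl (2Z,6E)-9-[(2R,3S)-3-({[tert-butyl(dimethyl)silyl]oxy}methyl)-3-methyloxiran-2-yl]-3-[(diethoxyphosphoryl)oxy]-7-methylnona-2,6-dienoate
Conditions: NaH, Et2O, 0 °C; then (EtO)2P(O)Cl
Reagents that add atoms: diethyl chlorophosphate, CCOP(=O)(Cl)OCC
Why: O-Phosphorylation of the chelated sodium enolate of the β-keto ester should give the Z-enol phosphate (phosphate cis to the ester), which fixes the geometry of the later allylsilane.

Step 9
Reactants: 11 Z-enol phosphate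
Product: 12 methyl (2Z,6E)-9-[(2R,3S)-3-({[tert-butyl(dimethyl)silyl]oxy}methyl)-3-methyloxiran-2-yl]-7-methyl-3-[(trimethylsilyl)methyl]nona-2,6-dienoate
Conditions: Me3SiCH2MgCl (2.5 equiv), Ni(acac)2 (5 mol %), THF, 0 °C to rt
Reagents that add atoms: (trimethylsilyl)methylmagnesium chloride, C[Si](C)(C)C[Mg]Cl
Why: Nickel-catalysed Kumada-type coupling of the enol phosphate proceeds with retention of olefin geometry, so the silylmethyl group ends cis to the ester carbon (C7 trans to C11); the hindered Grignard reagent should spare the ester and the epoxide.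

Step 10
Reactants: 12 allylsilane ester
Product: 13 (2Z,6E)-9-[(2R,3S)-3-({[tert-butyl(dimethyl)silyl]oxy}methyl)-3-methyloxiran-2-yl]-7-methyl-3-[(trimethylsilyl)methyl]nona-2,6-dien-1-ol
Conditions: i-Bu2AlH (2.5 equiv), CH2Cl2, −78 °C; aq. potassium sodium tartrate
Reagents that add atoms: none
Why: 1,2-Reduction of the enoate to the allylic alcohol under non-acidic conditions keeps the allylsilane and the epoxide.

Step 11
Reactants: 13 allylic alcohol
Product: 14 tert-butyl{[(2S,3R)-3-[(3E,7Z)-9-chloro-3-methyl-7-[(trimethylsilyl)methyl]nona-3,7-dien-1-yl]-2-methyloxiran-2-yl]methoxy}dimethylsilane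
Conditions: NCS, Me2S, CH2Cl2, −20 to 0 °C
Reagents that add atoms: N-chlorosuccinimide, ClN1C(=O)CCC1=O
Why: Corey–Kim chlorination converts the primary allylic alcohol into the chloride through an alkoxysulfonium salt under neutral conditions, without allylic transposition and without acid that would attack the allylsilane or the epoxide.

Step 12
Reactants: 15 (R)-2,2-dimethyl-1,3-dioxolane-4-carbaldehyde
Product: 16 (S)-4-ethynyl-2,2-dimethyl-1,3-dioxolane
Conditions: dimethyl (1-diazo-2-oxopropyl)phosphonate, K2CO3, MeOH, 0 °C to rt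
Reagents that add atoms: dimethyl (1-diazo-2-oxopropyl)phosphonate, COP(=O)(OC)C(=[N+]=[N-])C(C)=O
Why: Ohira–Bestmann homologation turns the aldehyde into the terminal alkyne under mild carbonate conditions; the stereocentre (the future C14) is not touched and only its descriptor changes.

Step 13
Reactants: 16 (S)-4-ethynyl-2,2-dimethyl-1,3-dioxolane
Product: 17 (S)-but-3-yne-1,2-diol
Conditions: 1 M aq. HCl, THF, rt; neutralise, evaporate
Reagents that add atoms: none
Why: Acid hydrolysis of the acetonide frees the diol at this early stage, so that no acid is needed later when the epoxide and the allylsilane are present.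

Step 14
Reactants: 14 allylic chloride; 17 (S)-but-3-yne-1,2-diol
Product: 18 (2S,6Z,10E)-13-[(2R,3S)-3-({[tert-butyl(dimethyl)silyl]oxy}methyl)-3-methyloxiran-2-yl]-11-methyl-7-[(trimethylsilyl)methyl]trideca-6,10-dien-3-yne-1,2-diol
Conditions: CuI, NaI, K2CO3, DMF, rt
Reagents that add atoms: none
Why: Copper acetylide alkynylation of the allylic halide (allylic iodide formed in the flask by Finkelstein exchange) should attack the primary terminus and give the skipped enyne with the olefin geometry kept; free hydroxyls are tolerated.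

Step 15
Reactants: 18 skipped enyne diol
Product: 19 (2R,3E,6Z,10E)-13-[(2R,3S)-3-({[tert-butyl(dimethyl)silyl]oxy}methyl)-3-methyloxiran-2-yl]-11-methyl-3-(tributylstannyl)-7-[(trimethylsilyl)methyl]trideca-3,6,10-triene-1,2-diol (spatial arrangement at the carbinol unchanged)
Conditions: Bu3SnH, Mo(CO)3(CNtBu)3 (5 mol %), hydroquinone, THF, 55 °C
Reagents that add atoms: tributyltin hydride, CCCC[SnH](CCCC)CCCC
Why: Molybdenum-catalysed syn-hydrostannation of a propargylic alcohol should place tin on the alkyne carbon next to the carbinol (C13) and hydrogen on C12, and the cis addition fixes the later 12E geometry.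

Step 16
Reactants: 19 vinylstannane
Product: 20 (2R,3E,6Z,10E)-13-[(2R,3S)-3-({[tert-butyl(dimethyl)silyl]oxy}methyl)-3-methyloxiran-2-yl]-3-iodo-11-methyl-7-[(trimethylsilyl)methyl]trideca-3,6,10-triene-1,2-diol
Conditions: I2 (1.05 equiv), NaHCO3, CH2Cl2, −78 to 0 °C
Reagents that add atoms: iodine, II
Why: Iododestannylation is an ipso substitution with retention of geometry, and at low temperature the vinylstannane should react far faster than the allylsilane or the olefins.

Step 17
Reactants: 20 vinyl iodide diol
Product: 21 (3E,4S)-3-{(3Z,7E)-10-[(2R,3S)-3-({[tert-butyl(dimethyl)silyl]oxy}methyl)-3-methyloxiran-2-yl]-8-methyl-4-[(trimethylsilyl)methyl]deca-3,7-dien-1-ylidene}-4-hydroxyoxolan-2-one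
Conditions: Pd(PPh3)4 (5 mol %), CO (1 atm), Et3N, MeCN, 50 °C
Reagents that add atoms: carbon monoxide, [C-]#[O+]
Why: Palladium-catalysed carbonylative lactonisation (oxidative addition, CO insertion, capture of the acyl palladium by the primary C15 hydroxyl in a five-membered closure) keeps the olefin geometry and gives the E-alkylidene lactone; the C14 hydroxyl would give only a strained four-membered lactone and stays free.

Step 18
Reactants: 21 hydroxy lactone
Product: 22 (3E,4S)-4-{[tert-butyl(dimethyl)silyl]oxy}-3-{(3Z,7E)-10-[(2R,3S)-3-({[tert-butyl(dimethyl)silyl]oxy}methyl)-3-methyloxiran-2-yl]-8-methyl-4-[(trimethylsilyl)methyl]deca-3,7-dien-1-ylidene}oxolan-2-one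
Conditions: TBSCl, imidazole, DMF, 0 °C to rt
Reagents that add atoms: tert-butyldimethylsilyl chloride, CC(C)(C)[Si](C)(C)Cl
Why: Silylation under weakly basic conditions masks the allylic C14 hydroxyl so that it neither consumes nor directs the Lewis acid in the key step.

Step 19
Reactants: 22 epoxy diene allylsilane lactone
Product: 23 14,19-bis-O-(tert-butyldimethylsilyl)andrographolide
Conditions: MeAlCl2 (3 equiv), CH2Cl2, −78 °C; Et3N/MeOH, then aq. potassium sodium tartrate
Reagents that add atoms: none
Why: Epoxide-initiated, allylsilane-terminated cation–olefin bicyclisation: MeAlCl2 activates the oxirane, the C5=C10 olefin attacks C4 anti to the departing oxygen, and the resulting C10 cation is captured by C9 of the allylsilane, whose β-silyl cation loses the silyl group to leave only the exocyclic C8=C17 olefin. Ring A closes first by 6-endo opening of the epoxide at its tertiary carbon, and ring B closes last by 6-endo-trig attack of the allylsilane on C10 (C9–C10 bond), both through a chair–chair array with the C3–O bond equatorial. C4 is set by inversion of the (Z)-derived epoxide (the CH2OSi arm cis to the chain becomes the axial C19), C5 and C10 by anti addition across the E-olefin (trans ring fusion, C20 axial), and C9 by the geometry of the allylsilane (C7 and C11 trans, so C11 ends equatorial), all relative to the C3 carbinol from step 5, which therefore fixes the absolute configuration. The step needs opening at C4 and not at C3 (the tertiary centre and the chair alignment secure it), activation of the epoxide in the presence of the lactone (excess Lewis acid; the enoate olefin is electron-poor and takes no part, and O14 is silylated) and one-directional termination (the silicon secures it). The closest known reaction type is the MeAlCl2-promoted bicyclisation of epoxy diene allylsilanes to 3-hydroxy decalins with an exocyclic 8(17)-olefin.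

Step 20
Reactants: 23 14,19-bis-O-(tert-butyldimethylsilyl)andrographolide
Product: 24 andrographolide
Conditions: HF·pyridine, pyridine/THF, 0 °C to rt
Reagents that add atoms: none
Why: Fluoride-driven cleavage of both Si–O bonds under buffered, non-basic conditions should avoid the base-induced loss of the C14 oxygen to which the alkylidene hydroxy lactone is prone.

**Compound list**

1 | geranyl chloride, (2E)-1-chloro-3,7-dimethylocta-2,6-diene | CC(C)=CCC/C(C)=C/CCl | starting material
2 | racemic 3-[(3E)-5-chloro-3-methylpent-3-en-1-yl]-2,2-dimethyloxirane | CC1(C)OC1CC/C(C)=C/CCl | intermediate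
3 | (4E)-6-chloro-4-methylhex-4-enal | O=CCC/C(C)=C/CCl | intermediate
4 | ethyl 2-[bis(2,2,2-trifluoroethoxy)phosphoryl]propanoate | CCOC(=O)C(C)P(=O)(OCC(F)(F)F)OCC(F)(F)F | starting material
5 | ethyl (2Z,6E)-8-chloro-2,6-dimethylocta-2,6-dienoate | CCOC(=O)/C(C)=C\CC/C(C)=C/CCl | intermediate
6 | (2Z,6E)-8-chloro-2,6-dimethylocta-2,6-dien-1-ol | OC/C(C)=C\CC/C(C)=C/CCl | intermediate
7 | [(2S,3R)-3-[(3E)-5-chloro-3-methylpent-3-en-1-yl]-2-methyloxiran-2-yl]methanol | C[C@@]1(CO)O[C@@H]1CC/C(C)=C/CCl | intermediate
8 | tert-butyl{[(2S,3R)-3-[(3E)-5-chloro-3-methylpent-3-en-1-yl]-2-methyloxiran-2-yl]methoxy}dimethylsilane | C[C@@]1(CO[Si](C)(C)C(C)(C)C)O[C@@H]1CC/C(C)=C/CCl | intermediate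
9 | methyl acetoacetate (methyl 3-oxobutanoate) | COC(=O)CC(C)=O | starting material
10 | methyl (6E)-9-[(2R,3S)-3-({[tert-butyl(dimethyl)silyl]oxy}methyl)-3-methyloxiran-2-yl]-7-methyl-3-oxonon-6-enoate | C[C@@]1(CO[Si](C)(C)C(C)(C)C)O[C@@H]1CC/C(C)=C/CCC(=O)CC(=O)OC | intermediate
11 | methyl (2Z,6E)-9-[(2R,3S)-3-({[tert-butyl(dimethyl)silyl]oxy}methyl)-3-methyloxiran-2-yl]-3-[(diethoxyphosphoryl)oxy]-7-methylnona-2,6-dienoate | C[C@@]1(CO[Si](C)(C)C(C)(C)C)O[C@@H]1CC/C(C)=C/CC/C(OP(=O)(OCC)OCC)=C/C(=O)OC | intermediate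
12 | methyl (2Z,6E)-9-[(2R,3S)-3-({[tert-butyl(dimethyl)silyl]oxy}methyl)-3-methyloxiran-2-yl]-7-methyl-3-[(trimethylsilyl)methyl]nona-2,6-dienoate | C[C@@]1(CO[Si](C)(C)C(C)(C)C)O[C@@H]1CC/C(C)=C/CC/C(C[Si](C)(C)C)=C/C(=O)OC | intermediate
13 | (2Z,6E)-9-[(2R,3S)-3-({[tert-butyl(dimethyl)silyl]oxy}methyl)-3-methyloxiran-2-yl]-7-methyl-3-[(trimethylsilyl)methyl]nona-2,6-dien-1-ol | C[C@@]1(CO[Si](C)(C)C(C)(C)C)O[C@@H]1CC/C(C)=C/CC/C(C[Si](C)(C)C)=C/CO | intermediate
14 | tert-butyl{[(2S,3R)-3-[(3E,7Z)-9-chloro-3-methyl-7-[(trimethylsilyl)methyl]nona-3,7-dien-1-yl]-2-methyloxiran-2-yl]methoxy}dimethylsilane | C[C@@]1(CO[Si](C)(C)C(C)(C)C)O[C@@H]1CC/C(C)=C/CC/C(C[Si](C)(C)C)=C/CCl | intermediate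
15 | (R)-2,2-dimethyl-1,3-dioxolane-4-carbaldehyde ((R)-glyceraldehyde acetonide) | O=C[C@H]1COC(C)(C)O1 | starting material
16 | (S)-4-ethynyl-2,2-dimethyl-1,3-dioxolane | C#C[C@H]1COC(C)(C)O1 | intermediate
17 | (S)-but-3-yne-1,2-diol | C#C[C@H](O)CO | intermediate
18 | (2S,6Z,10E)-13-[(2R,3S)-3-({[tert-butyl(dimethyl)silyl]oxy}methyl)-3-methyloxiran-2-yl]-11-methyl-7-[(trimethylsilyl)methyl]trideca-6,10-dien-3-yne-1,2-diol | C[C@@]1(CO[Si](C)(C)C(C)(C)C)O[C@@H]1CC/C(C)=C/CC/C(C[Si](C)(C)C)=C/CC#C[C@H](O)CO | intermediate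
19 | (2R,3E,6Z,10E)-13-[(2R,3S)-3-({[tert-butyl(dimethyl)silyl]oxy}methyl)-3-methyloxiran-2-yl]-11-methyl-3-(tributylstannyl)-7-[(trimethylsilyl)methyl]trideca-3,6,10-triene-1,2-diol | C[C@@]1(CO[Si](C)(C)C(C)(C)C)O[C@@H]1CC/C(C)=C/CC/C(C[Si](C)(C)C)=C/C/C=C(/[Sn](CCCC)(CCCC)CCCC)[C@H](O)CO | intermediate
20 | (2R,3E,6Z,10E)-13-[(2R,3S)-3-({[tert-butyl(dimethyl)silyl]oxy}methyl)-3-methyloxiran-2-yl]-3-iodo-11-methyl-7-[(trimethylsilyl)methyl]trideca-3,6,10-triene-1,2-diol | C[C@@]1(CO[Si](C)(C)C(C)(C)C)O[C@@H]1CC/C(C)=C/CC/C(C[Si](C)(C)C)=C/C/C=C(/I)[C@H](O)CO | intermediate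
21 | (3E,4S)-3-{(3Z,7E)-10-[(2R,3S)-3-({[tert-butyl(dimethyl)silyl]oxy}methyl)-3-methyloxiran-2-yl]-8-methyl-4-[(trimethylsilyl)methyl]deca-3,7-dien-1-ylidene}-4-hydroxyoxolan-2-one | C[C@@]1(CO[Si](C)(C)C(C)(C)C)O[C@@H]1CC/C(C)=C/CC/C(C[Si](C)(C)C)=C/C/C=C1/C(=O)OC[C@H]1O | intermediate
22 | (3E,4S)-4-{[tert-butyl(dimethyl)silyl]oxy}-3-{(3Z,7E)-10-[(2R,3S)-3-({[tert-butyl(dimethyl)silyl]oxy}methyl)-3-methyloxiran-2-yl]-8-methyl-4-[(trimethylsilyl)methyl]deca-3,7-dien-1-ylidene}oxolan-2-one | C[C@@]1(CO[Si](C)(C)C(C)(C)C)O[C@@H]1CC/C(C)=C/CC/C(C[Si](C)(C)C)=C/C/C=C1/C(=O)OC[C@H]1O[Si](C)(C)C(C)(C)C | intermediate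
23 | 14,19-bis-O-(tert-butyldimethylsilyl)andrographolide | C=C1CC[C@@H]2[C@](C)(CO[Si](C)(C)C(C)(C)C)[C@H](O)CC[C@@]2(C)[C@@H]1C/C=C1/C(=O)OC[C@H]1O[Si](C)(C)C(C)(C)C | intermediate
24 | andrographolide | C=C1CC[C@@H]2[C@](C)(CO)[C@H](O)CC[C@@]2(C)[C@@H]1C/C=C1/C(=O)OC[C@H]1O | target

**Step count and risks**

Total step count: 20. Longest linear sequence: 18 steps (steps 1–11 and 14–20); steps 12–13 make the side fragment 17.

The three steps most likely to fail:

Step 19 (key step). What may go wrong: the oxophilic aluminium reagent is drained by the lactone carbonyl and the silyl ethers, so that epoxide opening becomes slower than ionisation or loss of the allylic C14 silyloxy group, or the cascade stalls after ring A. Fallback: the protecting group at O14 is replaced by a temporary aluminium chelate ring. It sets out from hydroxy lactone 21 (step 18 is left out). The first equivalent of MeAlCl2 should turn the free C14 hydroxyl into an aluminium alkoxide, which is no leaving group and binds the neighbouring lactone carbonyl in a six-membered chelate. The further equivalents are then free to trigger the same epoxide/allylsilane bicyclisation, with ring B still closed last. Work-up should give 19-O-(tert-butyldimethylsilyl)andrographolide F1, and HF·pyridine as in step 20 brings the route back at 24. This fallback does not help if the cascade stalls for reasons unrelated to O14.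

Step 15. What may go wrong: the tin hydride adds with the wrong regiochemistry (tin at C12) or isomerises the skipped enyne, and the iodination that follows must also spare the allylsilane. Fallback: the tin and iodine detour is replaced by a palladium-catalysed cyclocarbonylation of the homopropargylic alcohol. It sets out from enyne diol 18. With PdI2/PBu3 (or PdCl2(PPh3)2/SnCl2), CO and MeCN at 60–75 °C, the alkoxycarbonyl palladium species formed at the primary C15 hydroxyl adds syn across the alkyne in the only ring size available. Ring size fixes the regiochemistry and the syn addition gives the E-alkylidene lactone, so the route comes back at 21. The Lewis-acid-free catalyst would be tried first because of the epoxide. New compounds: none F0.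

Step 14. What may go wrong: the 4-silyl-substituted allylic chloride ionises with loss of silicon (1,4-elimination to a 2-substituted butadiene), or the copper acetylide attacks in the SN2′ sense. Fallback: the order of events is changed so that the C11–C12 bond is made before silicon is on board. It sets out from enol phosphate 11. Reduction with i-Bu2AlH as in step 10 should give (2Z,6E)-9-[(2R,3S)-3-({[tert-butyl(dimethyl)silyl]oxy}methyl)-3-methyloxiran-2-yl]-1-hydroxy-7-methylnona-2,6-dien-3-yl diethyl phosphate F2. Corey–Kim chlorination as in step 11 gives the silicon-free chloride (2Z,6E)-9-[(2R,3S)-3-({[tert-butyl(dimethyl)silyl]oxy}methyl)-3-methyloxiran-2-yl]-1-chloro-7-methylnona-2,6-dien-3-yl diethyl phosphate F3. Copper-mediated coupling with 17 as in step 14 gives (2S,6Z,10E)-13-[(2R,3S)-3-({[tert-butyl(dimethyl)silyl]oxy}methyl)-3-methyloxiran-2-yl]-1,2-dihydroxy-11-methyltrideca-6,10-dien-3-yn-7-yl diethyl phosphate F4. The nickel-catalysed coupling of step 9 with excess Me3SiCH2MgCl (the diol carried as its magnesium alkoxide) then installs the allylsilane last and brings the route back at 18.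

Further compounds
F1 | step 19 | 19-O-(tert-butyldimethylsilyl)andrographolide | C=C1CC[C@@H]2[C@](C)(CO[Si](C)(C)C(C)(C)C)[C@H](O)CC[C@@]2(C)[C@@H]1C/C=C1/C(=O)OC[C@H]1O
F0 | step 15 | none | none
F2 | step 14 | (2Z,6E)-9-[(2R,3S)-3-({[tert-butyl(dimethyl)silyl]oxy}methyl)-3-methyloxiran-2-yl]-1-hydroxy-7-methylnona-2,6-dien-3-yl diethyl phosphate | C[C@@]1(CO[Si](C)(C)C(C)(C)C)O[C@@H]1CC/C(C)=C/CC/C(OP(=O)(OCC)OCC)=C/CO
F3 | step 14 | (2Z,6E)-9-[(2R,3S)-3-({[tert-butyl(dimethyl)silyl]oxy}methyl)-3-methyloxiran-2-yl]-1-chloro-7-methylnona-2,6-dien-3-yl diethyl phosphate | C[C@@]1(CO[Si](C)(C)C(C)(C)C)O[C@@H]1CC/C(C)=C/CC/C(OP(=O)(OCC)OCC)=C/CCl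
F4 | step 14 | (2S,6Z,10E)-13-[(2R,3S)-3-({[tert-butyl(dimethyl)silyl]oxy}methyl)-3-methyloxiran-2-yl]-1,2-dihydroxy-11-methyltrideca-6,10-dien-3-yn-7-yl diethyl phosphate | C[C@@]1(CO[Si](C)(C)C(C)(C)C)O[C@@H]1CC/C(C)=C/CC/C(OP(=O)(OCC)OCC)=C/CC#C[C@H](O)CO
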